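Ring C (the pyran ring) is opened at the bond between C4 and C4a. C4 is benzylic to the acylphloroglucinol ring and ortho to two of its free hydroxyls, so it can be the exocyclic carbon of an ortho-quinone methide; C4a of ring A, ortho to the ether oxygen O1, can add to it. In one operation an (R)-3-aryl-3-aryloxypropanal condenses with dodecanoylphloroglucinol, the ortho-quinone methide forms, and the tethered ring A closes ring C by Friedel–Crafts conjugate addition, placing the new C4 substituent cis to the C2 aryl group. C2 itself comes from an asymmetric allylboration followed by a Mitsunobu inversion.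

Key step: step 5

Remark: flavan numbering is used (O1, C2, C3, C4, C4a, C5–C8, C8a; ring A = benzo ring, ring B = 4-hydroxyphenyl group, ring C = pyran ring); the target is the 2,4-cis isomer, (2R,4R). The sense of induction in step 2 (S catalyst, Si-face attack, S alcohol) is assumed and should be checked on the first batch.

**Step 1**
Reactants: 1 phloroglucinol; 2 dodecanoyl chloride
Product: 3 1-(2,4,6-trihydroxyphenyl)dodecan-1-one
Conditions: AlCl3 (3.5 equiv), PhNO2/CH2Cl2, 0 → 60 °C; then ice/aq. HCl
Reagents that add atoms: none
Why: Friedel–Crafts acylation of the symmetric, highly nucleophilic arene should stop after one C-acylation because the chelated aryl ketone deactivates the ring, and all three ring positions are equivalent.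

**Step 2**
Reactants: 4 4-formylphenyl acetate; 5 allylboronic acid pinacol ester
Product: 7 4-[(1S)-1-hydroxybut-3-en-1-yl]phenyl acetate, via homoallyl pinacol borate 6 (not isolated)
Conditions: (S)-TRIP phosphoric acid [(S)-3,3'-bis(2,4,6-triisopropylphenyl)-1,1'-binaphthyl-2,2'-diyl hydrogen phosphate, 5 mol %], toluene, −30 °C; then H2O
Reagents that add atoms: none
Why: Chiral phosphoric acid-catalysed allylboration through a chair-like six-membered transition state, in which the catalyst activates the boronate and shields one aldehyde face, should deliver the allyl group to the Si face and set the S carbinol, the aryl acetate being inert.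

**Step 3**
Reactants: 7 4-[(1S)-1-hydroxybut-3-en-1-yl]phenyl acetate; 8 3-hydroxyphenyl acetate
Product: 9 3-{[(1R)-1-(4-acetoxyphenyl)but-3-en-1-yl]oxy}phenyl acetate
Conditions: PPh3, DIAD (diisopropyl azodicarboxylate), toluene, 0 °C → rt
Reagents that add atoms: none
Why: Mitsunobu etherification proceeds by SN2 displacement of the alkoxyphosphonium ion by the phenoxide, so the S carbinol should be inverted to the R ether, and the para-acetoxy group, which is not a donor, disfavours ionisation.

**Step 4**
Reactants: 9 3-{[(1R)-1-(4-acetoxyphenyl)but-3-en-1-yl]oxy}phenyl acetate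
Product: 11 4-[(1R)-1-(3-acetoxyphenoxy)-3-oxopropyl]phenyl acetate, via secondary ozonide 10 (not isolated)
Conditions: O3, CH2Cl2, −78 °C (to first blue colour); Me2S, −78 °C → rt; water wash to remove formaldehyde; used at once
Reagents that add atoms: ozone, [O-][O+]=O
Why: Ozonolysis with reductive work-up cleaves the only alkene while both acetoxy-deactivated arenes should survive, and the neutral work-up avoids β-elimination of the aryloxy group, leaving C2 untouched.

**Step 5**
Reactants: 11 4-[(1R)-1-(3-acetoxyphenoxy)-3-oxopropyl]phenyl acetate; 3 1-(2,4,6-trihydroxyphenyl)dodecan-1-one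
Product: 14 4-[(2R,4R)-7-acetoxy-4-(3-dodecanoyl-2,4,6-trihydroxyphenyl)-3,4-dihydro-2H-chromen-2-yl]phenyl acetate, via benzylic carbinol adduct 12 (not isolated), via ortho-quinone methide 13 (not isolated)
Conditions: 11 added over 1 h to 3 (1.2 equiv), TsOH·H2O (20 mol %), (CF3)2CHOH/CH2Cl2 1:1 (0.05 M), 0 °C → rt
Reagents that add atoms: none
Why: TsOH in the ionising, non-basic solvent should first promote Friedel–Crafts hydroxyalkylation of the free ring position of 3 by the aldehyde (12), the carbinol then loses water through its ortho hydroxyl to the ortho-quinone methide 13 (a C4 benzylic cation when protonated), and C4a of ring A adds to C4 and rearomatises. The closest known reaction types are the acid-mediated double arylation of an aldehyde in which one arene is a tethered aryl ether (xanthene and 4-arylchroman syntheses) and the conjugate arylation of acylphloroglucinol ortho-quinone methides made by Knoevenagel-type condensation. Ring C closes in a 6-exo-trig mode with respect to the exocyclic C4=C bond of 13, through the C4–C4a bond. The new C4 stereocentre is controlled by C2: in the chair-like transition state the C2 aryl group is equatorial and the bulky phloroglucinol ring lies anti to the C4a–C8a bond, away from the face of ring A, which should give the 2,4-cis (4R) product. The step needs the phloroglucinol to add before ring A does, ring closure para to the acetoxy group and no ionisation at C2; the two acetates are meant to secure this, since acetoxy-substituted ring A is far less nucleophilic than 3 towards the aldehyde yet can still trap the intramolecular cation at its less hindered ortho position, and the para-acetoxy group of ring B destabilises a C2 cation. Adducts of 13 with a second molecule of 3 are reversible under acid whereas ring closure is not, so material should funnel to 14.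

**Step 6**
Reactants: 14 4-[(2R,4R)-7-acetoxy-4-(3-dodecanoyl-2,4,6-trihydroxyphenyl)-3,4-dihydro-2H-chromen-2-yl]phenyl acetate
Product: 15 1-{2,4,6-trihydroxy-3-[(2R,4R)-7-hydroxy-2-(4-hydroxyphenyl)-3,4-dihydro-2H-chromen-4-yl]phenyl}dodecan-1-one
Conditions: K2CO3 (0.5 equiv), degassed MeOH, 0 °C → rt, argon; then dilute aq. HCl to pH 4
Reagents that add atoms: none
Why: Base-catalysed transesterification (Zemplén-type methanolysis) should remove both aryl acetates at low temperature without touching the aryl ketone or the C2 and C4 centres.

**Compound list**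

1 | phloroglucinol | Oc1cc(O)cc(O)c1 | starting material
2 | dodecanoyl chloride | CCCCCCCCCCCC(Cl)=O | starting material
3 | 1-(2,4,6-trihydroxyphenyl)dodecan-1-one | CCCCCCCCCCCC(=O)c1c(O)cc(O)cc1O | intermediate
4 | 4-formylphenyl acetate | CC(=O)Oc1ccc(C=O)cc1 | starting material
5 | allylboronic acid pinacol ester | C=CCB1OC(C)(C)C(C)(C)O1 | starting material
6 | pinacol borate ester of the S homoallylic alcohol | CC(=O)Oc1ccc([C@H](CC=C)OB2OC(C)(C)C(C)(C)O2)cc1 | intermediate (not isolated)
7 | 4-[(1S)-1-hydroxybut-3-en-1-yl]phenyl acetate | CC(=O)Oc1ccc([C@@H](O)CC=C)cc1 | intermediate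
8 | 3-hydroxyphenyl acetate | CC(=O)Oc1cccc(O)c1 | starting material
9 | 3-{[(1R)-1-(4-acetoxyphenyl)but-3-en-1-yl]oxy}phenyl acetate | CC(=O)Oc1ccc([C@@H](CC=C)Oc2cccc(OC(C)=O)c2)cc1 | intermediate
10 | secondary ozonide (1,2,4-trioxolane) of 9, mixture at the trioxolane carbon | CC(=O)Oc1ccc([C@@H](CC2OCOO2)Oc2cccc(OC(C)=O)c2)cc1 | intermediate (not isolated)
11 | 4-[(1R)-1-(3-acetoxyphenoxy)-3-oxopropyl]phenyl acetate | CC(=O)Oc1ccc([C@@H](CC=O)Oc2cccc(OC(C)=O)c2)cc1 | intermediate
12 | 4-[(1R)-1-(3-acetoxyphenoxy)-3-(3-dodecanoyl-2,4,6-trihydroxyphenyl)-3-hydroxypropyl]phenyl acetate, both carbinol epimers | CCCCCCCCCCCC(=O)c1c(O)cc(O)c(C(O)C[C@H](c2ccc(OC(C)=O)cc2)Oc2cccc(OC(C)=O)c2)c1O | intermediate (not isolated)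
13 | ortho-quinone methide of the acylphloroglucinol ring with C4 as exocyclic carbon, (R) at C2 | CCCCCCCCCCCC(=O)C1=C(O)C(=CC[C@H](c2ccc(OC(C)=O)cc2)Oc2cccc(OC(C)=O)c2)C(=O)C=C1O | intermediate (not isolated)
14 | 4-[(2R,4R)-7-acetoxy-4-(3-dodecanoyl-2,4,6-trihydroxyphenyl)-3,4-dihydro-2H-chromen-2-yl]phenyl acetate | CCCCCCCCCCCC(=O)c1c(O)cc(O)c([C@@H]2C[C@H](c3ccc(OC(C)=O)cc3)Oc3cc(OC(C)=O)ccc32)c1O | intermediate
15 | 1-{2,4,6-trihydroxy-3-[(2R,4R)-7-hydroxy-2-(4-hydroxyphenyl)-3,4-dihydro-2H-chromen-4-yl]phenyl}dodecan-1-one | CCCCCCCCCCCC(=O)c1c(O)cc(O)c([C@@H]2C[C@H](c3ccc(O)cc3)Oc3cc(O)ccc32)c1O | target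

Total step count: 6. Longest linear sequence: 5 steps (steps 2 to 6); step 1 supplies the second fragment.

**Steps most likely to fail**

Step 5. Ring A may add to the protonated aldehyde before 3 does, which would hand the configuration at C4 to an intermolecular attack with poor facial control; protic acid may also eliminate 3-acetoxyphenol from 11 before it is captured. The fallback sets out from 11 and 3 and comes back at 14, and separates the two carbon–carbon bond formations with a boron template. Heating 11, 3 and PhB(OH)2 with catalytic propionic acid in toluene at 80 °C over 4 Å molecular sieves (Nagata ortho-hydroxyalkylation) should give the cyclic phenylboronate (4H-1,3,2-benzodioxaborin) F1. Here the aldehyde is delivered inside a phenol–boronate complex and therefore only to the phloroglucinol ring. F1 is isolated and then opened with BF3·OEt2 in CH2Cl2 at −40 → 0 °C to the same ortho-quinone methide 13, which should close to 14.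

Step 4. The free β-aryloxy aldehyde may lose 3-acetoxyphenol by elimination on concentration or storage, or lose configuration at C2 by elimination and re-addition. The fallback sets out from 9 and comes back at 14, and never liberates the aldehyde. Ozonolysis of 9 in CH2Cl2/MeOH at −78 °C, Me2S quench, then trimethyl orthoformate and catalytic TsOH in the same pot should give the dimethyl acetal F2, which is stable to chromatography. F2 replaces 11 in step 5, where the acid ionises the acetal to an oxocarbenium ion that 3 attacks; the benzylic methyl ether so formed collapses to 13 and on to 14.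

Step 3. The activated benzylic alkoxyphosphonium ion may ionise (ion-pair return, erosion of enantiomeric purity) or undergo elimination to the 1-arylbutadiene. The fallback sets out from 4 and 5 and comes back at 9, and forms the ether at oxygen so that the carbinol C–O bond is never broken. Step 2 run with (R)-TRIP phosphoric acid gives the enantiomeric alcohol 4-[(1R)-1-hydroxybut-3-en-1-yl]phenyl acetate F3. 3-Acetoxyphenylboronic acid F4 is converted with KHF2 into potassium (3-acetoxyphenyl)trifluoroborate F5. Chan–Lam O-arylation of F3 with F5 (Cu(OAc)2 10 mol %, DMAP, 4 Å molecular sieves, O2, CH2Cl2, rt) is neutral and proceeds with retention, so it should give 9.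

**Further compounds**

F1 | step 5 | 4H-1,3,2-benzodioxaborin (cyclic phenylboronate of carbinol 12 through the hydroxyl para to the acyl group), (R) at C2 | CCCCCCCCCCCC(=O)c1c(O)cc2OB(c3ccccc3)OC(C[C@H](c3ccc(OC(C)=O)cc3)Oc3cccc(OC(C)=O)c3)c2c1O
F2 | step 4 | 4-[(1R)-1-(3-acetoxyphenoxy)-3,3-dimethoxypropyl]phenyl acetate | CC(=O)Oc1ccc([C@@H](CC(OC)OC)Oc2cccc(OC(C)=O)c2)cc1
F3 | step 3 | 4-[(1R)-1-hydroxybut-3-en-1-yl]phenyl acetate | CC(=O)Oc1ccc([C@H](O)CC=C)cc1
F4 | step 3 | 3-acetoxyphenylboronic acid | CC(=O)Oc1cccc(B(O)O)c1
F5 | step 3 | potassium (3-acetoxyphenyl)trifluoroborate | CC(=O)Oc1cccc([B-](F)(F)F)c1.[K+]
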